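The leftover in the summer run caught my eye: by 20.0 h, other capture product held 9.5% of the substrate charged, while 0.70 equiv of second nucleophile had been on offer. I took the second nucleophile as standing near its charge fraction through the capture, assumed the same of the first nucleophile as a rough simplification, and asked how a feed bends the competition between them.

| flask | substrate | first nucleophile | second nucleophile | remark | time |
|---|---|---|---|---|---|
| summer | 0.10 M | 0.60 equiv | 0.70 equiv | run made earlier |  |
| dusk | 0.10 M | 0.84 equiv | 0.70 equiv | run made earlier |  |
| noon | 0.10 M | 1.3 equiv | 0.70 equiv | run made earlier |  |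
| spring | 0.10 M | 0.60 equiv | 1.4 equiv | run made earlier |  |
| Thursday's | 0.10 M | 0.600 equiv (fed, over 25 min) | 0.700 equiv | all else is in the flask from the start; the feed brings no volume worth counting | 20 h |
| Sunday's | 0.10 M | 0.600 equiv | 0.700 equiv (fed, over 4.0 h) | all else is in the flask from the start; the feed brings no volume worth counting | 20 h |
| Monday's | 0.10 M | 0.600 equiv | 0.700 equiv | everything together at the start | 20 h |
| Wednesday's | 0.10 M | 0.600 equiv (fed, over 4.0 h) | 0.700 equiv | all else is in the flask from the start; the feed brings no volume worth counting | 20 h |

- summer (time / h: target / %, other capture product / %, substrate / %): 2.50: 13.2, 4.3, 15.2; 8.00: 12.3, 7.4, 2.2; 12.0: 11.1, 9.1, 0.8; 20.0: 13.2, 9.5, 0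
- dusk (time / h: target / %, other capture product / %, substrate / %): 4.00: 13.8, 6.2, 6.9; 8.00: 14.4, 7.2, 0.1; 12.0: 14.6, 7.1, 0.4; 15.0: 16.5, 8.4, 0
- noon (time / h: target / %, other capture product / %, substrate / %): 4.00: 16.9, 2.7, 9.6; 8.00: 16.6, 6.4, 1.0; 12.0: 17.2, 3.5, 1.0; 15.0: 17.2, 7.2, 0.4
- spring (time / h: target / %, other capture product / %, substrate / %): 1.33: 9.9, 6.9, 26.7; 3.00: 11.0, 12.1, 10.5; 6.00: 9.9, 14.4, 2.6; 15.0: 10.1, 15.4, 0

(standard deviation of a reading: 1 percentage point)

- percent here means substrate units held: one homo dimer or idle adduct counts as two
- what is said of target includes idle adduct
- what was read earlier has a scatter of 1 percentage point, one standard deviation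
- reactions considered so far: substrate + target <-> idle adduct; second nucleophile + intermediate -> other capture product; 2 substrate -> homo dimer; substrate -> intermediate; intermediate -> solvolysis product; target <-> isomer of the product; first nucleophile + intermediate -> target
- in an amount of target, one idle adduct counts as one target

- the flask with the highest share of target in target plus other capture product ("all alike" if they lie within 1.5 percentage points) (Thursday's / Sunday's / Monday's / Wednesday's / all alike)
- share of target in target plus other capture product at the end, Thursday's
- share of target in target plus other capture product at the end, Sunday's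
- share of target in target plus other capture product at the end, Monday's
- share of target in target plus other capture product at the end, Wednesday's

1. The summer run gave the moment's ratio. Its end ratio of target to other capture product, divided by the ratio of the charges, is an apparent selectivity factor of 1.62. As readings, spring gave 1.53 and noon 1.29.

2. I drew Wednesday's ratio, with the first nucleophile pumped in steadily. It starts at zero and climbs by 0.347 h⁻¹.

3. The substrate reading of 15.2% at 2.50 h gave a single exponential with a time constant of 1.33 h, which I assumed capture follows.

4. On my curve for Wednesday's, the ratio crosses unity at 2.88 h, earlier than the feed ends, with 11.5% of the substrate left by my exponential.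

5. On the same curve, the knee comes at 4.0 h, with 4.94% left by my exponential, and the ratio then levels at 1.39.

6. Weighting the fed fraction by the substrate present gave 0.315. This is my feed share, the fraction of a fed charge in the flask at the average moment of capture. Multiplying the level by it gave Wednesday's 30.5%. Dividing by it gave Sunday's 81.5%, my highest, above the unfed 58.2%.

7. The forecast named Sunday's, with Thursday's 56%, Sunday's 71%, Monday's 57% and Wednesday's 44%. Of the loss to the isomer of the product it wrote “that equilibrium loss should scale all flasks alike”. My reckoning parted from it at Wednesday's, 30.5% against 44%.

8. The flasks gave Thursday's 52.8%, Sunday's 74.1%, Monday's 56.4% and Wednesday's 32.3%, with Sunday's highest.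

    substrate + target ⇌ idle adduct, settled at all times (K = 6.60 M⁻¹)
    second nucleophile + intermediate → other capture product (k = 0.0470 M⁻¹ s⁻¹)
    2 substrate → homo dimer (k = 0.00150 M⁻¹ s⁻¹)
    substrate → intermediate (k = 1.00 × 10⁻⁴ s⁻¹)
    intermediate → solvolysis product (k = 0.00420 s⁻¹)
    target ⇌ isomer of the product (K = 1.00, k = 9.70 × 10⁻⁵ s⁻¹)
    first nucleophile + intermediate → target (k = 0.170 M⁻¹ s⁻¹)

Wednesday's ended at 32.3%, against 30.5% from my reckoning and 44% from the forecast, with 78% of its first nucleophile still left at 20.0 h. Read backwards from that share, the feed share of Wednesday's came to 0.343, against my 0.315. Turned the other way up for the fed second nucleophile, the feed share had given Sunday's 81.5%, and Sunday's ended at 74.1%.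

(The numbers in the tables are calculated with constants of no real substance; noise was put on by code.)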